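Closing ring A last through the C4a–C5 bond is the disconnection on which everything rests. Ring A is an acylphloroglucinol, so its atoms C5–C6–C7–C8 can be carried as an aryloxy β-keto ester chain on C8a of a preformed (2S)-dihydropyran-4-one ring C, in which the enol ether O1–C8a and the C4 vinylogous ester stand in for two chain carbonyls. One magnesium-mediated Claisen closure then delivers the aromatic ring with the free 5,7-diol, the C6 aryl ether in place and C2 untouched. Its precursor is an ethyl 2-aryloxy-3-oxobutanoate that carries the benzyl-protected flavone on oxygen and the (S)-pyranone at C4; the side chain is attached by soft-enolisation acylation of a pyranone-6-acetate, so no strong base meets ring C.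

Key step: step 11

Assumption: compounds 16–20 are carried as mixtures of epimers and enol tautomers at the aryloxy carbon (18 and 19 also at the neighbouring CH), which does not matter because that carbon becomes aromatic C6; all numbered starting materials are taken as catalogue compounds.

Step 1
Reactants: 1 1-[4-(benzyloxy)phenyl]ethan-1-one; 2 diethyl carbonate
Product: 3 ethyl 3-[4-(benzyloxy)phenyl]-3-oxopropanoate
Conditions: NaH (2.2 equiv), (EtO)2CO (3 equiv), THF, reflux; then aq. HCl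
Reagents that add atoms: none
Why: Crossed Claisen condensation of the ketone enolate with non-enolisable diethyl carbonate, pulled to completion by deprotonation of the β-keto ester that forms.

Step 2
Reactants: 3 ethyl 3-[4-(benzyloxy)phenyl]-3-oxopropanoate
Product: 4 ethyl (3S)-3-[4-(benzyloxy)phenyl]-3-hydroxypropanoate
Conditions: RuCl[(S,S)-TsDPEN](p-cymene) (1 mol %), HCO2H–Et3N (5:2), 40 °C
Reagents that add atoms: none
Why: Noyori asymmetric transfer hydrogenation: the Ru–H/N–H pair of the (S,S) catalyst should deliver hydride to the Re face of the aryl ketone (aryl held against the η6-arene), which sets the carbinol as S as with other aryl ketones, and leaves the ester and the benzyl ether alone.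

Step 3
Reactants: 4 ethyl (3S)-3-[4-(benzyloxy)phenyl]-3-hydroxypropanoate; 5 allyl 3-oxobutanoate
Product: 7 allyl 2-{(2S)-2-[4-(benzyloxy)phenyl]-4-oxo-3,4-dihydro-2H-pyran-6-yl}acetate, via hydroxy diketo ester 6 (not isolated)
Conditions: 5 (3 equiv), LiN(i-Pr)2 (6 equiv), THF, −78 → 0 °C; then 4, −40 → 0 °C; AcOH; crude, pyridinium p-toluenesulfonate (0.1 equiv), CH2Cl2, rt
Reagents that add atoms: none
Why: Huckin–Weiler Claisen acylation: the γ-carbon of the acetoacetate dianion adds to the ethyl ester of 4 (carried as its lithium alkoxide), and under mild acid the 7-OH of 6 adds to the C3 ketone (the only six-membered option) and water is lost towards C4 to give the vinylogous ester, the C–O bond at the stereocentre staying untouched so that 3S becomes 2S.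

Step 4
Reactants: 8 1-(2,4,6-trihydroxyphenyl)ethan-1-one
Product: 9 1-[2,4-bis(benzyloxy)-6-hydroxyphenyl]ethan-1-one
Conditions: BnBr (2.1 equiv), K2CO3 (2.2 equiv), DMF, rt
Reagents that add atoms: benzyl bromide, BrCc1ccccc1
Why: Williamson etherification: the 4-OH and one ortho OH are benzylated, after which the last ortho OH is tied up in a hydrogen bond to the acetyl group and should stay free with two equivalents of halide.

Step 5
Reactants: 9 1-[2,4-bis(benzyloxy)-6-hydroxyphenyl]ethan-1-one; 10 4-(methoxymethoxy)benzaldehyde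
Product: 11 (2E)-1-[2,4-bis(benzyloxy)-6-hydroxyphenyl]-3-[4-(methoxymethoxy)phenyl]prop-2-en-1-one
Conditions: KOH (50 % aq.), EtOH–THF, rt; then aq. HCl
Reagents that add atoms: none
Why: Claisen–Schmidt condensation of the acetophenone enolate with the non-enolisable aldehyde, the methoxymethyl acetal and the benzyl ethers being stable to hydroxide.

Step 6
Reactants: 11 (2E)-1-[2,4-bis(benzyloxy)-6-hydroxyphenyl]-3-[4-(methoxymethoxy)phenyl]prop-2-en-1-one
Product: 13 5,7-bis(benzyloxy)-2-(4-hydroxyphenyl)-4H-chromen-4-one, via MOM-protected flavone 12 (not isolated)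
Conditions: I2 (0.1 equiv), DMSO, 120 °C; then 3 M HCl, MeOH–THF, 55 °C
Reagents that add atoms: none
Why: Iodine-catalysed oxidative cyclisation of the 2'-hydroxychalcone (oxa-Michael closure, then iodination–elimination with DMSO as terminal oxidant), followed by acid cleavage of the methoxymethyl acetal, which the benzyl ethers should survive.

Step 7
Reactants: 13 5,7-bis(benzyloxy)-2-(4-hydroxyphenyl)-4H-chromen-4-one; 14 diethyl 2-chloropropanedioate
Product: 15 diethyl 2-{4-[5,7-bis(benzyloxy)-4-oxo-4H-chromen-2-yl]phenoxy}propanedioate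
Conditions: K2CO3 (1.5 equiv), DMF, 50 °C
Reagents that add atoms: none
Why: Williamson etherification by SN2 of the single free phenoxide on the α-chloromalonate, which puts the future C6–O bond on an sp3 carbon before that carbon meets the pyranone, so that no carbenoid or halogenation chemistry is needed beside the nucleophilic pyranone carbon.

Step 8
Reactants: 15 diethyl 2-{4-[5,7-bis(benzyloxy)-4-oxo-4H-chromen-2-yl]phenoxy}propanedioate
Product: 16 2-{4-[5,7-bis(benzyloxy)-4-oxo-4H-chromen-2-yl]phenoxy}-3-ethoxy-3-oxopropanoic acid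
Conditions: KOH (1.05 equiv), EtOH–THF, 0 °C → rt; then cold 1 M HCl
Reagents that add atoms: potassium hydroxide, [K+].[OH-]
Why: Mono-saponification of a malonate: once the first ester is cleaved the carboxylate shields the second from the single equivalent of hydroxide, and the flavone tolerates cold dilute base.

Step 9
Reactants: 16 2-{4-[5,7-bis(benzyloxy)-4-oxo-4H-chromen-2-yl]phenoxy}-3-ethoxy-3-oxopropanoic acid; 7 allyl 2-{(2S)-2-[4-(benzyloxy)phenyl]-4-oxo-3,4-dihydro-2H-pyran-6-yl}acetate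
Product: 18 1-allyl 5-ethyl 2-{(2S)-2-[4-(benzyloxy)phenyl]-4-oxo-3,4-dihydro-2H-pyran-6-yl}-4-{4-[5,7-bis(benzyloxy)-4-oxo-4H-chromen-2-yl]phenoxy}-3-oxopentanedioate, via acid chloride 17 (not isolated)
Conditions: 16, (COCl)2 (1.3 equiv), DMF (cat.), CH2Cl2, 0 °C → rt, evaporate; then 7, MgCl2 (2 equiv), Et3N (3 equiv), MeCN–CH2Cl2, 0 °C → rt
Reagents that add atoms: none
Why: Rathke-type magnesium-mediated soft-enolisation C-acylation: MgCl2/Et3N can enolise only the CH2 flanked by the allyl ester and the vinylogous ester carbon C6 (never C3–H), and the chelated enolate should be acylated by 17 at that exocyclic carbon, which keeps the pyranone conjugation.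

Step 10
Reactants: 18 1-allyl 5-ethyl 2-{(2S)-2-[4-(benzyloxy)phenyl]-4-oxo-3,4-dihydro-2H-pyran-6-yl}-4-{4-[5,7-bis(benzyloxy)-4-oxo-4H-chromen-2-yl]phenoxy}-3-oxopentanedioate
Product: 20 ethyl 2-{4-[5,7-bis(benzyloxy)-4-oxo-4H-chromen-2-yl]phenoxy}-4-{(2S)-2-[4-(benzyloxy)phenyl]-4-oxo-3,4-dihydro-2H-pyran-6-yl}-3-oxobutanoate, via β-keto acid 19 (not isolated)
Conditions: Pd(PPh3)4 (5 mol %), morpholine (2 equiv), THF, 0 °C → rt; then aq. citric acid
Reagents that add atoms: none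
Why: Tsuji–Trost deallylation: zerovalent palladium ionises the allyl ester, morpholine takes the allyl group, and the β-keto acid 19 should lose CO2 at room temperature under neutral conditions that leave C2, the benzyl ethers and the ethyl ester alone.

Step 11
Reactants: 20 ethyl 2-{4-[5,7-bis(benzyloxy)-4-oxo-4H-chromen-2-yl]phenoxy}-4-{(2S)-2-[4-(benzyloxy)phenyl]-4-oxo-3,4-dihydro-2H-pyran-6-yl}-3-oxobutanoate
Product: 21 (2S)-2-[4-(benzyloxy)phenyl]-6-{4-[5,7-bis(benzyloxy)-4-oxo-4H-chromen-2-yl]phenoxy}-5,7-dihydroxy-2,3-dihydro-4H-chromen-4-one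
Conditions: Mg(OEt)2 (4 equiv), EtOH–THF (1:1), 0.01 M, 50 °C; then cold 1 M HCl
Reagents that add atoms: none
Why: Proposed new method: Mg(OEt)2 deprotonates the two acidic side-chain sites (the aryloxy CH and the CH2 between C8a and the ketone), and the dienolate from the CH2, which runs through C8a=C4a to the C4 oxygen, should attack through its α-carbon C4a the ethyl ester that magnesium holds in a chelate with the side-chain ketone, after which loss of ethoxide and two enolisations give the aromatic 5,7-diol. The closest known reaction type is the magnesium-alkoxide-promoted Claisen (Dieckmann-type) cyclisation of open-chain or pyrone-masked 3,5,7-triketo esters to acylphloroglucinols; what has not been shown is a dihydropyran-4-one carbon as the nucleophile. Ring A closes in a 6-exo-trig mode at the ester carbonyl. No stereocenter is created; C2 should be carried through because the weak base is consumed at the two side-chain sites and does not reach the much less acidic C3–H, and because the product sits as a magnesium 5-O/4-O chelate and 7-phenoxide that resists retro-oxa-Michael opening. The regiochemistry is secured by the mask: O1 is already on C8a and C4 is a vinylogous ester carbonyl, so the only other conceivable closure (aryloxy carbon onto C4=O) would bridge ring C across C4 and C8a and is excluded, and the aryl ether can only end up on C6.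

Step 12
Reactants: 21 (2S)-2-[4-(benzyloxy)phenyl]-6-{4-[5,7-bis(benzyloxy)-4-oxo-4H-chromen-2-yl]phenoxy}-5,7-dihydroxy-2,3-dihydro-4H-chromen-4-one
Product: 22 (2S)-2-[4-(benzyloxy)phenyl]-6-{4-[5,7-bis(benzyloxy)-4-oxo-4H-chromen-2-yl]phenoxy}-5-hydroxy-7-methoxy-2,3-dihydro-4H-chromen-4-one
Conditions: Me3SiCHN2 (1.3 equiv), MeOH–toluene (1:4), 0 °C → rt
Reagents that add atoms: trimethylsilyldiazomethane, C[Si](C)(C)C=[N+]=[N-]
Why: O-methylation by diazomethane released from Me3SiCHN2 in methanol: only the acidic 7-OH para to the C4 carbonyl should react, since the 5-OH is locked in a hydrogen bond to C4=O, and the neutral medium cannot open ring C.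

Step 13
Reactants: 22 (2S)-2-[4-(benzyloxy)phenyl]-6-{4-[5,7-bis(benzyloxy)-4-oxo-4H-chromen-2-yl]phenoxy}-5-hydroxy-7-methoxy-2,3-dihydro-4H-chromen-4-one
Product: 23 (2S)-6-[4-(5,7-dihydroxy-4-oxo-4H-chromen-2-yl)phenoxy]-5-hydroxy-2-(4-hydroxyphenyl)-7-methoxy-2,3-dihydro-4H-chromen-4-one (CNP0269971.1)
Conditions: H2 (1 atm), 10 % Pd/C, EtOAc–THF–MeOH, rt
Reagents that add atoms: none
Why: Catalytic hydrogenolysis of the three aryl benzyl ethers, which under balloon pressure at room temperature should be much faster than reduction of the flavone C2=C3 bond, the flavanone carbonyl or the benzylic C2–O1 bond.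

Compound list
1 | 1-[4-(benzyloxy)phenyl]ethan-1-one | CC(=O)c1ccc(OCc2ccccc2)cc1 | starting material
2 | diethyl carbonate | CCOC(=O)OCC | starting material
3 | ethyl 3-[4-(benzyloxy)phenyl]-3-oxopropanoate | CCOC(=O)CC(=O)c1ccc(OCc2ccccc2)cc1 | intermediate
4 | ethyl (3S)-3-[4-(benzyloxy)phenyl]-3-hydroxypropanoate | CCOC(=O)C[C@H](O)c1ccc(OCc2ccccc2)cc1 | intermediate
5 | allyl 3-oxobutanoate (allyl acetoacetate) | CC(=O)CC(=O)OCC=C | starting material
6 | allyl (7S)-7-[4-(benzyloxy)phenyl]-7-hydroxy-3,5-dioxoheptanoate | C=CCOC(=O)CC(=O)CC(=O)C[C@H](O)c1ccc(OCc2ccccc2)cc1 | intermediate (not isolated)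
7 | allyl 2-{(2S)-2-[4-(benzyloxy)phenyl]-4-oxo-3,4-dihydro-2H-pyran-6-yl}acetate | C=CCOC(=O)CC1=CC(=O)C[C@@H](c2ccc(OCc3ccccc3)cc2)O1 | intermediate
8 | 1-(2,4,6-trihydroxyphenyl)ethan-1-one | CC(=O)c1c(O)cc(O)cc1O | starting material
9 | 1-[2,4-bis(benzyloxy)-6-hydroxyphenyl]ethan-1-one | CC(=O)c1c(O)cc(OCc2ccccc2)cc1OCc1ccccc1 | intermediate
10 | 4-(methoxymethoxy)benzaldehyde | COCOc1ccc(C=O)cc1 | starting material
11 | (2E)-1-[2,4-bis(benzyloxy)-6-hydroxyphenyl]-3-[4-(methoxymethoxy)phenyl]prop-2-en-1-one | COCOc1ccc(/C=C/C(=O)c2c(O)cc(OCc3ccccc3)cc2OCc2ccccc2)cc1 | intermediate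
12 | 5,7-bis(benzyloxy)-2-[4-(methoxymethoxy)phenyl]-4H-chromen-4-one | COCOc1ccc(-c2cc(=O)c3c(OCc4ccccc4)cc(OCc5ccccc5)cc3o2)cc1 | intermediate (not isolated)
13 | 5,7-bis(benzyloxy)-2-(4-hydroxyphenyl)-4H-chromen-4-one | Oc1ccc(-c2cc(=O)c3c(OCc4ccccc4)cc(OCc5ccccc5)cc3o2)cc1 | intermediate
14 | diethyl 2-chloropropanedioate (diethyl chloromalonate) | CCOC(=O)C(Cl)C(=O)OCC | starting material
15 | diethyl 2-{4-[5,7-bis(benzyloxy)-4-oxo-4H-chromen-2-yl]phenoxy}propanedioate | CCOC(=O)C(Oc1ccc(-c2cc(=O)c3c(OCc4ccccc4)cc(OCc5ccccc5)cc3o2)cc1)C(=O)OCC | intermediate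
16 | 2-{4-[5,7-bis(benzyloxy)-4-oxo-4H-chromen-2-yl]phenoxy}-3-ethoxy-3-oxopropanoic acid (racemic) | CCOC(=O)C(Oc1ccc(-c2cc(=O)c3c(OCc4ccccc4)cc(OCc5ccccc5)cc3o2)cc1)C(=O)O | intermediate
17 | ethyl 2-{4-[5,7-bis(benzyloxy)-4-oxo-4H-chromen-2-yl]phenoxy}-3-chloro-3-oxopropanoate | CCOC(=O)C(Oc1ccc(-c2cc(=O)c3c(OCc4ccccc4)cc(OCc5ccccc5)cc3o2)cc1)C(=O)Cl | intermediate (not isolated)
18 | 1-allyl 5-ethyl 2-{(2S)-2-[4-(benzyloxy)phenyl]-4-oxo-3,4-dihydro-2H-pyran-6-yl}-4-{4-[5,7-bis(benzyloxy)-4-oxo-4H-chromen-2-yl]phenoxy}-3-oxopentanedioate (epimers at C2 and C4 of the diester) | CCOC(=O)C(Oc1ccc(-c2cc(=O)c3c(OCc4ccccc4)cc(OCc5ccccc5)cc3o2)cc1)C(=O)C(C(=O)OCC=C)C1=CC(=O)C[C@@H](c2ccc(OCc3ccccc3)cc2)O1 | intermediate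
19 | 2-{(2S)-2-[4-(benzyloxy)phenyl]-4-oxo-3,4-dihydro-2H-pyran-6-yl}-4-{4-[5,7-bis(benzyloxy)-4-oxo-4H-chromen-2-yl]phenoxy}-5-ethoxy-3,5-dioxopentanoic acid | CCOC(=O)C(Oc1ccc(-c2cc(=O)c3c(OCc4ccccc4)cc(OCc5ccccc5)cc3o2)cc1)C(=O)C(C(=O)O)C1=CC(=O)C[C@@H](c2ccc(OCc3ccccc3)cc2)O1 | intermediate (not isolated)
20 | ethyl 2-{4-[5,7-bis(benzyloxy)-4-oxo-4H-chromen-2-yl]phenoxy}-4-{(2S)-2-[4-(benzyloxy)phenyl]-4-oxo-3,4-dihydro-2H-pyran-6-yl}-3-oxobutanoate (epimers at the aryloxy carbon) | CCOC(=O)C(Oc1ccc(-c2cc(=O)c3c(OCc4ccccc4)cc(OCc5ccccc5)cc3o2)cc1)C(=O)CC1=CC(=O)C[C@@H](c2ccc(OCc3ccccc3)cc2)O1 | intermediate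
21 | (2S)-2-[4-(benzyloxy)phenyl]-6-{4-[5,7-bis(benzyloxy)-4-oxo-4H-chromen-2-yl]phenoxy}-5,7-dihydroxy-2,3-dihydro-4H-chromen-4-one | Oc1cc2c(c(O)c1Oc1ccc(-c3cc(=O)c4c(OCc5ccccc5)cc(OCc6ccccc6)cc4o3)cc1)C(=O)C[C@@H](c1ccc(OCc7ccccc7)cc1)O2 | intermediate
22 | (2S)-2-[4-(benzyloxy)phenyl]-6-{4-[5,7-bis(benzyloxy)-4-oxo-4H-chromen-2-yl]phenoxy}-5-hydroxy-7-methoxy-2,3-dihydro-4H-chromen-4-one | COc1cc2c(c(O)c1Oc1ccc(-c3cc(=O)c4c(OCc5ccccc5)cc(OCc6ccccc6)cc4o3)cc1)C(=O)C[C@@H](c1ccc(OCc7ccccc7)cc1)O2 | intermediate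
23 | (2S)-6-[4-(5,7-dihydroxy-4-oxo-4H-chromen-2-yl)phenoxy]-5-hydroxy-2-(4-hydroxyphenyl)-7-methoxy-2,3-dihydro-4H-chromen-4-one | COc1cc2c(c(O)c1Oc1ccc(-c3cc(=O)c4c(O)cc(O)cc4o3)cc1)C(=O)C[C@@H](c1ccc(O)cc1)O2 | target

Total step count: 13. Longest linear sequence: 10 steps (8 → 9 → 11 → 13 → 15 → 16 → 18 → 20 → 21 → 22 → 23, steps 4–13). The pyranone arm (steps 1–3) joins at step 9.

Steps most likely to fail

Step 11 (key step). The dienolate carbon C4a may be too weak a nucleophile towards an ester that is itself enolised and chelated. Retro-Claisen cleavage of the β-keto ester by ethoxide could then compete, or enolisation at C3 could open ring C and erode the configuration at C2. The fallback uses known chemistry, makes ring A aromatic first and sets C2 last; it sets out from 9 and comes back at 23. Compound 9 is condensed with 4-fluorobenzaldehyde (KOH, EtOH) to (2E)-1-[2,4-bis(benzyloxy)-6-hydroxyphenyl]-3-(4-fluorophenyl)prop-2-en-1-one F1, which I2 in DMSO oxidises to 5,7-bis(benzyloxy)-2-(4-fluorophenyl)-4H-chromen-4-one F2. Separately, Elbs persulfate oxidation (K2S2O8, aq. NaOH, then acid) of commercial 1-(2-hydroxy-4,6-dimethoxyphenyl)ethan-1-one should give 1-(3,6-dihydroxy-2,4-dimethoxyphenyl)ethan-1-one F3. Claisen formylation (ethyl formate, NaH) and acid cyclodehydration turn this into 6-hydroxy-5,7-dimethoxy-4H-chromen-4-one F4. SNAr of the phenoxide of F4 on the fluoroarene of F2 (Cs2CO3, DMSO, 110 °C) should give 6-{4-[5,7-bis(benzyloxy)-4-oxo-4H-chromen-2-yl]phenoxy}-5,7-dimethoxy-4H-chromen-4-one F5. Palladium-catalysed asymmetric conjugate addition of [4-(benzyloxy)phenyl]boronic acid to the 2-unsubstituted chromone of F5 then sets C2 (Pd(OCOCF3)2, the t-BuPyOx enantiomer that delivers 2S, NH4PF6, water, ClCH2CH2Cl, 60 °C); the 2-aryl flavone enone is inert. This should give (2S)-2-[4-(benzyloxy)phenyl]-6-{4-[5,7-bis(benzyloxy)-4-oxo-4H-chromen-2-yl]phenoxy}-5,7-dimethoxy-2,3-dihydro-4H-chromen-4-one F6. BCl3 (CH2Cl2, −78 → 0 °C) then removes the three benzyl ethers and the chelated 5-O-methyl group, leaves the 7-O-methyl group and gives 23.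

Step 9. Soft enolisation of the vinylogous malonate may be incomplete, or the hindered, enolisable acid chloride may be lost to O-acylation and ketene dimerisation. The fallback builds the chain with a small acyl chloride and makes the aryl ether last; it sets out from 7 (with 13) and comes back at 20. Under the same MgCl2/Et3N conditions 7 is acylated with ethyl malonyl chloride to 1-allyl 5-ethyl 2-{(2S)-2-[4-(benzyloxy)phenyl]-4-oxo-3,4-dihydro-2H-pyran-6-yl}-3-oxopentanedioate F7. Pd(PPh3)4 with morpholine gives the acid 2-{(2S)-2-[4-(benzyloxy)phenyl]-4-oxo-3,4-dihydro-2H-pyran-6-yl}-5-ethoxy-3,5-dioxopentanoic acid F8, which should lose CO2 to ethyl 4-{(2S)-2-[4-(benzyloxy)phenyl]-4-oxo-3,4-dihydro-2H-pyran-6-yl}-3-oxobutanoate F9. Regitz diazo transfer (4-acetamidobenzenesulfonyl azide, Et3N, MeCN) at the β-keto ester CH2 gives ethyl 2-diazo-4-{(2S)-2-[4-(benzyloxy)phenyl]-4-oxo-3,4-dihydro-2H-pyran-6-yl}-3-oxobutanoate F10. Rh2(OAc)4-catalysed O–H insertion into phenol 13 (slow addition of F10 to excess 13, ClCH2CH2Cl, 60 °C, to outrun attack of the pyranone carbon on the carbenoid) then gives 20.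

Step 3. The lithium alkoxide of the unprotected β-hydroxy ester may undergo retro-aldol cleavage or simply resist acylation, and the benzylic carbinol may dehydrate during the acid closure. The fallback masks the carbinol and changes the acyl donor to an amide that adds once through a stable chelate; it sets out from 4 and comes back at 7. Silylation (t-BuMe2SiCl, imidazole, DMF) gives ethyl (3S)-3-[4-(benzyloxy)phenyl]-3-[(tert-butyldimethylsilyl)oxy]propanoate F11. Aminolysis (MeNH(OMe)·HCl, i-PrMgCl, THF, −20 °C) gives (3S)-3-[4-(benzyloxy)phenyl]-3-[(tert-butyldimethylsilyl)oxy]-N-methoxy-N-methylpropanamide F12. The dianion of 5 (2.2 equiv) adds to it to give allyl (7S)-7-[4-(benzyloxy)phenyl]-7-[(tert-butyldimethylsilyl)oxy]-3,5-dioxoheptanoate F13. HF·pyridine in MeCN removes the silyl group, and the freed alcohol should close as in step 3 (through 6) to 7.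

Further compounds
F1 | step 11 | (2E)-1-[2,4-bis(benzyloxy)-6-hydroxyphenyl]-3-(4-fluorophenyl)prop-2-en-1-one | O=C(/C=C/c1ccc(F)cc1)c1c(O)cc(OCc2ccccc2)cc1OCc1ccccc1
F2 | step 11 | 5,7-bis(benzyloxy)-2-(4-fluorophenyl)-4H-chromen-4-one | Fc1ccc(-c2cc(=O)c3c(OCc4ccccc4)cc(OCc5ccccc5)cc3o2)cc1
F3 | step 11 | 1-(3,6-dihydroxy-2,4-dimethoxyphenyl)ethan-1-one | CC(=O)c1c(O)cc(OC)c(O)c1OC
F4 | step 11 | 6-hydroxy-5,7-dimethoxy-4H-chromen-4-one | COc1cc2occc(=O)c2c(OC)c1O
F5 | step 11 | 6-{4-[5,7-bis(benzyloxy)-4-oxo-4H-chromen-2-yl]phenoxy}-5,7-dimethoxy-4H-chromen-4-one | COc1cc2occc(=O)c2c(OC)c1Oc1ccc(-c2cc(=O)c3c(OCc4ccccc4)cc(OCc5ccccc5)cc3o2)cc1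
F6 | step 11 | (2S)-2-[4-(benzyloxy)phenyl]-6-{4-[5,7-bis(benzyloxy)-4-oxo-4H-chromen-2-yl]phenoxy}-5,7-dimethoxy-2,3-dihydro-4H-chromen-4-one | COc1cc2c(c(OC)c1Oc1ccc(-c3cc(=O)c4c(OCc5ccccc5)cc(OCc6ccccc6)cc4o3)cc1)C(=O)C[C@@H](c1ccc(OCc7ccccc7)cc1)O2
F7 | step 9 | 1-allyl 5-ethyl 2-{(2S)-2-[4-(benzyloxy)phenyl]-4-oxo-3,4-dihydro-2H-pyran-6-yl}-3-oxopentanedioate | CCOC(=O)CC(=O)C(C(=O)OCC=C)C1=CC(=O)C[C@@H](c2ccc(OCc3ccccc3)cc2)O1
F8 | step 9 | 2-{(2S)-2-[4-(benzyloxy)phenyl]-4-oxo-3,4-dihydro-2H-pyran-6-yl}-5-ethoxy-3,5-dioxopentanoic acid | CCOC(=O)CC(=O)C(C(=O)O)C1=CC(=O)C[C@@H](c2ccc(OCc3ccccc3)cc2)O1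
F9 | step 9 | ethyl 4-{(2S)-2-[4-(benzyloxy)phenyl]-4-oxo-3,4-dihydro-2H-pyran-6-yl}-3-oxobutanoate | CCOC(=O)CC(=O)CC1=CC(=O)C[C@@H](c2ccc(OCc3ccccc3)cc2)O1
F10 | step 9 | ethyl 2-diazo-4-{(2S)-2-[4-(benzyloxy)phenyl]-4-oxo-3,4-dihydro-2H-pyran-6-yl}-3-oxobutanoate | CCOC(=O)C(=[N+]=[N-])C(=O)CC1=CC(=O)C[C@@H](c2ccc(OCc3ccccc3)cc2)O1
F11 | step 3 | ethyl (3S)-3-[4-(benzyloxy)phenyl]-3-[(tert-butyldimethylsilyl)oxy]propanoate | CCOC(=O)C[C@H](O[Si](C)(C)C(C)(C)C)c1ccc(OCc2ccccc2)cc1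
F12 | step 3 | (3S)-3-[4-(benzyloxy)phenyl]-3-[(tert-butyldimethylsilyl)oxy]-N-methoxy-N-methylpropanamide | CON(C)C(=O)C[C@H](O[Si](C)(C)C(C)(C)C)c1ccc(OCc2ccccc2)cc1
F13 | step 3 | allyl (7S)-7-[4-(benzyloxy)phenyl]-7-[(tert-butyldimethylsilyl)oxy]-3,5-dioxoheptanoate | C=CCOC(=O)CC(=O)CC(=O)C[C@H](O[Si](C)(C)C(C)(C)C)c1ccc(OCc2ccccc2)cc1
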